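**Strategy.** Everything rests on the C2–C1′ single bond that links two sp2 carbons: C2, the α-carbon of the C1(=O)–C2=C3 enone of the cyclohexenone ring, and C1′ of the (E)-C1′=C2′ alkene of the hydroxyheptenyl chain. A Suzuki–Miyaura coupling of a 2-iodoenone with an (E)-alkenylboronate forms this bond, completes the carbon skeleton and fixes the diene geometry in one operation. The iodoenone carries all three ring stereocentres; it derives from (1S,2S)-3-bromocyclohexa-3,5-diene-1,2-diol, whose C–Br carbon becomes C3 and whose cis-diol becomes C4/C5, with C6 set by enolate alkylation. The boronate derives from (R)-propylene oxide. One acid treatment then releases the target.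

Key step: step 14

Remark: ring atoms are numbered as in the final cyclohexenone (C1 carbonyl, C2 alkenyl-bearing, C3 hydroxymethyl-bearing, C4 and C5 carbinol carbons, C6 butenoate-bearing). The 5,6-trans arrangement at the enolisable C6 is assumed to be the thermodynamically preferred one, so that any enolisation after step 7 should converge on the required epimer.

Step 1
Reactants: 1 (1S,2S)-3-bromocyclohexa-3,5-diene-1,2-diol
Product: 2 (1S,2S)-3-bromocyclohex-3-ene-1,2-diol
Conditions: KO2CN=NCO2K, AcOH, MeOH, 0 °C → rt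
Reagents that add atoms: none
Why: Diimide generated in situ should transfer H2 in a concerted syn fashion only to the unhalogenated, less substituted C=C bond, because the bromo-substituted alkene is too hindered and electron-poor, so the vinyl bromide and both carbinol stereocentres survive (chemoselective diimide reduction).

Step 2
Reactants: 2 (1S,2S)-3-bromocyclohex-3-ene-1,2-diol
Product: 3 (3aS,7aS)-4-bromo-2,2-dimethyl-3a,6,7,7a-tetrahydro-1,3-benzodioxole
Conditions: 2,2-dimethoxypropane, p-TsOH (cat.), acetone, rt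
Reagents that add atoms: 2,2-dimethoxypropane, COC(C)(C)OC
Why: Acid-catalysed transketalisation of the cis-1,2-diol should give the cis-fused dioxolane (acetonide protection), which masks both hydroxyls and later shields one face of the ring.

Step 3
Reactants: 3 (3aS,7aS)-4-bromo-2,2-dimethyl-3a,6,7,7a-tetrahydro-1,3-benzodioxole
Product: 4 (4S,5S)-3-bromo-4,5-(isopropylidenedioxy)cyclohex-2-en-1-one
Conditions: CrO3, 3,5-dimethylpyrazole, CH2Cl2, −20 °C
Reagents that add atoms: chromium trioxide, O=[Cr](=O)=O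
Why: Allylic oxidation with the CrO3·3,5-dimethylpyrazole complex should convert the only allylic methylene (the future C1) into the ketone, the reaction type by which 1-halocycloalkenes give 3-halocycloalkenones, while the tertiary ring-fusion C–H is shielded.

Step 4
Reactants: 5 tert-butyl 2-bromopropanoate
Product: 7 tert-butyl 2-(triphenyl-λ5-phosphanylidene)propanoate, via phosphonium bromide 6 (not isolated)
Conditions: PPh3, toluene, 90 °C; then aq. NaOH, CH2Cl2, 0 °C
Reagents that add atoms: triphenylphosphine, c1ccc(cc1)P(c1ccccc1)c1ccccc1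
Why: SN2 quaternisation of triphenylphosphine by the α-bromo ester and deprotonation of the acidic α-C–H should give the ester-stabilised ylide (Wittig reagent preparation).

Step 5
Reactants: 7 tert-butyl 2-(triphenyl-λ5-phosphanylidene)propanoate; 8 1,4-dioxane-2,5-diol (glycolaldehyde dimer)
Product: 10 tert-butyl (2E)-4-hydroxy-2-methylbut-2-enoate, via glycolaldehyde monomer 9 (not isolated)
Conditions: CH2Cl2, reflux
Reagents that add atoms: none
Why: The dimer cracks to monomeric glycolaldehyde, which should undergo Wittig olefination with the stabilised α-methyl ylide under thermodynamic control to give the E-trisubstituted enoate.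

Step 6
Reactants: 10 tert-butyl (2E)-4-hydroxy-2-methylbut-2-enoate
Product: 11 tert-butyl (2E)-4-bromo-2-methylbut-2-enoate
Conditions: CBr4, PPh3, CH2Cl2, 0 °C
Reagents that add atoms: carbon tetrabromide, BrC(Br)(Br)Br
Why: Appel reaction: the primary allylic alcohol is activated as an alkoxyphosphonium ion and displaced by bromide at the primary carbon, which should leave the E-alkene untouched.

Step 7
Reactants: 4 (4S,5S)-3-bromo-4,5-(isopropylidenedioxy)cyclohex-2-en-1-one; 11 tert-butyl (2E)-4-bromo-2-methylbut-2-enoate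
Product: 13 (4S,5S,6S)-3-bromo-6-[(2E)-4-tert-butoxy-3-methyl-4-oxobut-2-en-1-yl]-4,5-(isopropylidenedioxy)cyclohex-2-en-1-one, via lithium enolate 12 (not isolated)
Conditions: LiN(SiMe3)2, THF, −78 °C; then 11, DMPU, −78 → −40 °C
Reagents that add atoms: none
Why: Kinetic deprotonation at C6 gives the cross-conjugated lithium enolate, whose C-alkylation by the reactive allylic bromide should occur on the convex face anti to the cis-fused dioxolane, setting C6 trans to the C5 oxygen (6S), the epimer expected to be thermodynamically preferred as well (enolate alkylation).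

Step 8
Reactants: 13 (4S,5S,6S)-3-bromo-6-[(2E)-4-tert-butoxy-3-methyl-4-oxobut-2-en-1-yl]-4,5-(isopropylidenedioxy)cyclohex-2-en-1-one
Product: 14 (4R,5S,6S)-6-[(2E)-4-tert-butoxy-3-methyl-4-oxobut-2-en-1-yl]-3-(hydroxymethyl)-4,5-(isopropylidenedioxy)cyclohex-2-en-1-one
Conditions: Bu3SnCH2OH, Pd(PPh3)4 (cat.), 1,4-dioxane, 80 °C
Reagents that add atoms: (tributylstannyl)methanol, CCCC[Sn](CCCC)(CCCC)CO
Why: Stille coupling: zerovalent palladium should add oxidatively to the activated β-bromoenone C–Br bond, and the α-oxygenated hydroxymethyl group is transferred from tin in preference to butyl.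

Step 9
Reactants: 14 (4R,5S,6S)-6-[(2E)-4-tert-butoxy-3-methyl-4-oxobut-2-en-1-yl]-3-(hydroxymethyl)-4,5-(isopropylidenedioxy)cyclohex-2-en-1-one
Product: 15 (4R,5S,6S)-6-[(2E)-4-tert-butoxy-3-methyl-4-oxobut-2-en-1-yl]-3-(hydroxymethyl)-2-iodo-4,5-(isopropylidenedioxy)cyclohex-2-en-1-one
Conditions: I2, pyridine, DMAP (cat.), CH2Cl2, rt, dark
Reagents that add atoms: iodine, II
Why: α-Iodination of the enone by reversible conjugate addition of the amine at C3, iodination of the resulting enolate at C2 and elimination of the amine (Baylis–Hillman-type addition–elimination) should place iodine only at C2.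

Step 10
Reactants: 16 (4-bromobut-1-yn-1-yl)trimethylsilane; 17 (R)-2-methyloxirane
Product: 19 (2R)-7-(trimethylsilyl)hept-6-yn-2-ol, via Grignard reagent 18 (not isolated)
Conditions: Mg, THF, rt; then CuI (cat.), 17, −30 → 0 °C; aq. NH4Cl
Reagents that add atoms: none
Why: The Grignard reagent should open the epoxide under CuI catalysis by SN2 attack at the unsubstituted carbon, so the C–O stereocentre of the chiral-pool epoxide is retained as (R).

Step 11
Reactants: 19 (2R)-7-(trimethylsilyl)hept-6-yn-2-ol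
Product: 20 tert-butyldimethyl{[(2R)-7-(trimethylsilyl)hept-6-yn-2-yl]oxy}silane
Conditions: TBSCl, imidazole, DMF, rt
Reagents that add atoms: tert-butyldimethylsilyl chloride, CC(C)(C)[Si](C)(C)Cl
Why: Standard silylation of the secondary alcohol with imidazole as base and nucleophilic catalyst; the stereocentre is not involved.

Step 12
Reactants: 20 tert-butyldimethyl{[(2R)-7-(trimethylsilyl)hept-6-yn-2-yl]oxy}silane
Product: 21 tert-butyl[(2R)-hept-6-yn-2-yloxy]dimethylsilane
Conditions: K2CO3 (cat.), MeOH, rt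
Reagents that add atoms: none
Why: Methoxide-mediated protodesilylation should cleave the alkynyl C–Si bond selectively, because the bulky silyl ether is inert to K2CO3/MeOH.

Step 13
Reactants: 21 tert-butyl[(2R)-hept-6-yn-2-yloxy]dimethylsilane
Product: 22 tert-butyldimethyl{[(2R,6E)-7-(4,4,5,5-tetramethyl-1,3,2-dioxaborolan-2-yl)hept-6-en-2-yl]oxy}silane
Conditions: pinacolborane, Cp2ZrHCl (cat.), Et3N (cat.), neat, 60 °C
Reagents that add atoms: pinacolborane, CC1(C)OBOC1(C)C
Why: Zirconium-hydride-catalysed syn, anti-Markovnikov hydroboration of the terminal alkyne with pinacolborane should give only the (E)-alkenylboronate.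

Step 14
Reactants: 15 (4R,5S,6S)-6-[(2E)-4-tert-butoxy-3-methyl-4-oxobut-2-en-1-yl]-3-(hydroxymethyl)-2-iodo-4,5-(isopropylidenedioxy)cyclohex-2-en-1-one; 22 tert-butyldimethyl{[(2R,6E)-7-(4,4,5,5-tetramethyl-1,3,2-dioxaborolan-2-yl)hept-6-en-2-yl]oxy}silane
Product: 23 (4R,5S,6S)-6-[(2E)-4-tert-butoxy-3-methyl-4-oxobut-2-en-1-yl]-2-[(1E,6R)-6-(tert-butyldimethylsilyloxy)hept-1-en-1-yl]-3-(hydroxymethyl)-4,5-(isopropylidenedioxy)cyclohex-2-en-1-one
Conditions: Pd(dppf)Cl2·CH2Cl2 (cat.), AsPh3, K3PO4, THF/H2O, rt, degassed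
Reagents that add atoms: none
Why: Zerovalent palladium inserts into the C2–I bond of 15, the phosphate-activated alkenylboronate 22 transmetalates with retention of its E geometry, and reductive elimination forms the C2–C1′ bond. The closest known reaction type is the Suzuki–Miyaura coupling of 2-iodocycloalkenones with alkenylboron reagents at room temperature. No ring is closed and no stereocentre is created; the C1′=C2′ geometry is inherited from the syn-hydroboration of step 13 and the C2=C3 geometry is fixed by the ring. The step needs chemoselective oxidative addition, which the single enone-activated C(sp2)–I bond secures, and it must not enolise C6 toward loss of the C5 oxygen and aromatisation, which the mild base and room temperature should secure. The free hydroxymethyl group, the tert-butyl ester, the silyl ether and the ketal should be inert to these conditions.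

Step 15
Reactants: 23 (4R,5S,6S)-6-[(2E)-4-tert-butoxy-3-methyl-4-oxobut-2-en-1-yl]-2-[(1E,6R)-6-(tert-butyldimethylsilyloxy)hept-1-en-1-yl]-3-(hydroxymethyl)-4,5-(isopropylidenedioxy)cyclohex-2-en-1-one
Product: 24 Pestallic acid O
Conditions: TFA/CH2Cl2/H2O, 0 °C → rt
Reagents that add atoms: none
Why: Aqueous trifluoroacetic acid should hydrolyse the acetonide, cleave the silyl ether and remove the tert-butyl group as isobutene in one operation under non-basic conditions that spare the β-hydroxy ketone, so no stereocentre is affected (global acidolysis).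

**Compound list**

1 | (1S,2S)-3-bromocyclohexa-3,5-diene-1,2-diol (whole-cell dihydroxylation product of bromobenzene) | O[C@H]1C=CC=C(Br)[C@H]1O | starting material
2 | (1S,2S)-3-bromocyclohex-3-ene-1,2-diol | O[C@H]1CCC=C(Br)[C@H]1O | intermediate
3 | (3aS,7aS)-4-bromo-2,2-dimethyl-3a,6,7,7a-tetrahydro-1,3-benzodioxole | C1C=C(Br)[C@H]2OC(C)(C)O[C@H]2C1 | intermediate
4 | (4S,5S)-3-bromo-4,5-(isopropylidenedioxy)cyclohex-2-en-1-one | O=C1C=C(Br)[C@H]2OC(C)(C)O[C@H]2C1 | intermediate
5 | tert-butyl 2-bromopropanoate (racemic) | CC(Br)C(=O)OC(C)(C)C | starting material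
6 | [1-(tert-butoxy)-1-oxopropan-2-yl]triphenylphosphonium bromide | CC(C(=O)OC(C)(C)C)[P+](c1ccccc1)(c1ccccc1)c1ccccc1.[Br-] | intermediate
7 | tert-butyl 2-(triphenyl-λ5-phosphanylidene)propanoate | CC(C(=O)OC(C)(C)C)=P(c1ccccc1)(c1ccccc1)c1ccccc1 | intermediate
8 | 1,4-dioxane-2,5-diol (glycolaldehyde dimer) | OC1COC(O)CO1 | starting material
9 | glycolaldehyde | OCC=O | intermediate
10 | tert-butyl (2E)-4-hydroxy-2-methylbut-2-enoate | C/C(=C\CO)C(=O)OC(C)(C)C | intermediate
11 | tert-butyl (2E)-4-bromo-2-methylbut-2-enoate | C/C(=C\CBr)C(=O)OC(C)(C)C | intermediate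
12 | lithium cross-conjugated dienolate of 4 (O–C1=C6, C2=C3), lithium (3aS,7aS)-7-bromo-2,2-dimethyl-3a,7a-dihydro-1,3-benzodioxol-5-olate | [Li]OC1=C[C@@H]2OC(C)(C)O[C@@H]2C(Br)=C1 | intermediate
13 | (4S,5S,6S)-3-bromo-6-[(2E)-4-tert-butoxy-3-methyl-4-oxobut-2-en-1-yl]-4,5-(isopropylidenedioxy)cyclohex-2-en-1-one | O=C1C=C(Br)[C@H]2OC(C)(C)O[C@H]2[C@@H]1C/C=C(\C)C(=O)OC(C)(C)C | intermediate
14 | (4R,5S,6S)-6-[(2E)-4-tert-butoxy-3-methyl-4-oxobut-2-en-1-yl]-3-(hydroxymethyl)-4,5-(isopropylidenedioxy)cyclohex-2-en-1-one | O=C1C=C(CO)[C@H]2OC(C)(C)O[C@H]2[C@@H]1C/C=C(\C)C(=O)OC(C)(C)C | intermediate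
15 | (4R,5S,6S)-6-[(2E)-4-tert-butoxy-3-methyl-4-oxobut-2-en-1-yl]-3-(hydroxymethyl)-2-iodo-4,5-(isopropylidenedioxy)cyclohex-2-en-1-one | O=C1C(I)=C(CO)[C@H]2OC(C)(C)O[C@H]2[C@@H]1C/C=C(\C)C(=O)OC(C)(C)C | intermediate
16 | (4-bromobut-1-yn-1-yl)trimethylsilane | C[Si](C)(C)C#CCCBr | starting material
17 | (R)-2-methyloxirane ((R)-propylene oxide) | C[C@@H]1CO1 | starting material
18 | [4-(trimethylsilyl)but-3-yn-1-yl]magnesium bromide | C[Si](C)(C)C#CCC[Mg]Br | intermediate
19 | (2R)-7-(trimethylsilyl)hept-6-yn-2-ol | C[C@@H](O)CCCC#C[Si](C)(C)C | intermediate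
20 | tert-butyldimethyl{[(2R)-7-(trimethylsilyl)hept-6-yn-2-yl]oxy}silane | C[C@H](CCCC#C[Si](C)(C)C)O[Si](C)(C)C(C)(C)C | intermediate
21 | tert-butyl[(2R)-hept-6-yn-2-yloxy]dimethylsilane | C#CCCC[C@@H](C)O[Si](C)(C)C(C)(C)C | intermediate
22 | tert-butyldimethyl{[(2R,6E)-7-(4,4,5,5-tetramethyl-1,3,2-dioxaborolan-2-yl)hept-6-en-2-yl]oxy}silane | CC1(C)OB(/C=C/CCC[C@@H](C)O[Si](C)(C)C(C)(C)C)OC1(C)C | intermediate
23 | (4R,5S,6S)-6-[(2E)-4-tert-butoxy-3-methyl-4-oxobut-2-en-1-yl]-2-[(1E,6R)-6-(tert-butyldimethylsilyloxy)hept-1-en-1-yl]-3-(hydroxymethyl)-4,5-(isopropylidenedioxy)cyclohex-2-en-1-one | O=C1C(/C=C/CCC[C@@H](C)O[Si](C)(C)C(C)(C)C)=C(CO)[C@H]2OC(C)(C)O[C@H]2[C@@H]1C/C=C(\C)C(=O)OC(C)(C)C | intermediate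
24 | Pestallic acid O, (2E)-4-[(1S,5R,6S)-5,6-dihydroxy-4-(hydroxymethyl)-3-[(1E,6R)-6-hydroxyhept-1-en-1-yl]-2-oxocyclohex-3-en-1-yl]-2-methylbut-2-enoic acid | C/C(=C\C[C@@H]1C(=O)C(/C=C/CCC[C@@H](C)O)=C(CO)[C@@H](O)[C@H]1O)C(=O)O | target

**Total step count:** 15

**Longest linear sequence:** 8 steps (steps 1, 2, 3, 7, 8, 9, 14, 15 from 1; the branch from 5 through steps 4, 5, 6, 7, 8, 9, 14, 15 is equally long).

**Steps most likely to fail**

Step 7. The lithium enolate may expel the C5 oxygen by β-elimination and then aromatise, may add in conjugate fashion to the bromoenoate with cyclopropane closure, or may be alkylated twice. The fallback avoids any free metal enolate and sets out from 4. Soft enolisation (TMSOTf, Et3N, CH2Cl2, 0 °C) should give the cross-conjugated silyl dienol ether {[(3aS,7aS)-7-bromo-2,2-dimethyl-3a,7a-dihydro-1,3-benzodioxol-5-yl]oxy}trimethylsilane F1. N-Bromosuccinimide in THF at −78 °C should brominate it at C6 to give (4S,5R,6S)-3,6-dibromo-4,5-(isopropylidenedioxy)cyclohex-2-en-1-one F2. Keck radical allylation (allyltributylstannane, AIBN, benzene, 80 °C) should replace the C6 bromine by allyl on the face anti to the dioxolane, a carbon radical not being prone to expel a β-alkoxy group, and give (4S,5S,6S)-3-bromo-4,5-(isopropylidenedioxy)-6-(prop-2-en-1-yl)cyclohex-2-en-1-one F3. Cross-metathesis of F3 with excess tert-butyl methacrylate (second-generation Hoveyda–Grubbs catalyst, CH2Cl2, 40 °C) should give the E-trisubstituted enoate and comes back to the route at 13.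

Step 3. Hydrogen abstraction next to the electron-poor vinyl bromide may be slow, and oxygen may be delivered with allylic transposition onto the bromine-bearing carbon or at the ring-fusion C–H. The fallback fixes the oxygen position by ionic chemistry and sets out from 1. Acetonide formation (2,2-dimethoxypropane, p-TsOH, acetone) should give (3aS,7aS)-4-bromo-2,2-dimethyl-3a,7a-dihydro-1,3-benzodioxole F4. N-Bromosuccinimide in THF/H2O at 0 °C should form the bromonium ion on the unhalogenated alkene anti to the dioxolane, and water should open it at the allylic carbon, giving the trans-bromohydrin (3aR,4R,5S,7aS)-4,7-dibromo-2,2-dimethyl-3a,4,5,7a-tetrahydro-1,3-benzodioxol-5-ol F5. One equivalent of Bu3SnH with AIBN (benzene, 80 °C) should remove the secondary alkyl bromine faster than the vinyl bromine and give the allylic alcohol (3aS,5R,7aS)-7-bromo-2,2-dimethyl-3a,4,5,7a-tetrahydro-1,3-benzodioxol-5-ol F6. Oxidation of F6 with MnO2 in CH2Cl2 comes back to the route at 4.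

Step 9. Conjugate addition of the amine to the fully substituted β-carbon C3 may be too slow, so that iodination stalls while the base slowly enolises the ketone. The fallback iodinates by an electrophilic pathway on a protected substrate and sets out from 14. Silylation (TBSCl, imidazole, DMF) should give (4R,5S,6S)-6-[(2E)-4-tert-butoxy-3-methyl-4-oxobut-2-en-1-yl]-3-{[(tert-butyldimethylsilyl)oxy]methyl}-4,5-(isopropylidenedioxy)cyclohex-2-en-1-one F7. Iodination with I2 and PhI(OCOCF3)2 in pyridine/CH2Cl2 (addition of trifluoroacetyl hypoiodite across the enone, then base-induced elimination) should give the 2-iodo derivative (4R,5S,6S)-6-[(2E)-4-tert-butoxy-3-methyl-4-oxobut-2-en-1-yl]-3-{[(tert-butyldimethylsilyl)oxy]methyl}-2-iodo-4,5-(isopropylidenedioxy)cyclohex-2-en-1-one F8. Suzuki–Miyaura coupling of F8 with 22 under the conditions of step 14 should give (4R,5S,6S)-6-[(2E)-4-tert-butoxy-3-methyl-4-oxobut-2-en-1-yl]-2-[(1E,6R)-6-(tert-butyldimethylsilyloxy)hept-1-en-1-yl]-3-{[(tert-butyldimethylsilyl)oxy]methyl}-4,5-(isopropylidenedioxy)cyclohex-2-en-1-one F9. The acid treatment of step 15 then removes both silyl ethers as well and comes back to the route at 24.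

**Further compounds**

F1 | step 7 | {[(3aS,7aS)-7-bromo-2,2-dimethyl-3a,7a-dihydro-1,3-benzodioxol-5-yl]oxy}trimethylsilane | C[Si](C)(C)OC1=C[C@@H]2OC(C)(C)O[C@@H]2C(Br)=C1
F2 | step 7 | (4S,5R,6S)-3,6-dibromo-4,5-(isopropylidenedioxy)cyclohex-2-en-1-one | O=C1C=C(Br)[C@H]2OC(C)(C)O[C@H]2[C@@H]1Br
F3 | step 7 | (4S,5S,6S)-3-bromo-4,5-(isopropylidenedioxy)-6-(prop-2-en-1-yl)cyclohex-2-en-1-one | O=C1C=C(Br)[C@H]2OC(C)(C)O[C@H]2[C@@H]1CC=C
F4 | step 3 | (3aS,7aS)-4-bromo-2,2-dimethyl-3a,7a-dihydro-1,3-benzodioxole | CC1(C)O[C@H]2C=CC=C(Br)[C@H]2O1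
F5 | step 3 | (3aR,4R,5S,7aS)-4,7-dibromo-2,2-dimethyl-3a,4,5,7a-tetrahydro-1,3-benzodioxol-5-ol | O[C@H]1C=C(Br)[C@H]2OC(C)(C)O[C@H]2[C@@H]1Br
F6 | step 3 | (3aS,5R,7aS)-7-bromo-2,2-dimethyl-3a,4,5,7a-tetrahydro-1,3-benzodioxol-5-ol | O[C@H]1C=C(Br)[C@H]2OC(C)(C)O[C@H]2C1
F7 | step 9 | (4R,5S,6S)-6-[(2E)-4-tert-butoxy-3-methyl-4-oxobut-2-en-1-yl]-3-{[(tert-butyldimethylsilyl)oxy]methyl}-4,5-(isopropylidenedioxy)cyclohex-2-en-1-one | O=C1C=C(CO[Si](C)(C)C(C)(C)C)[C@H]2OC(C)(C)O[C@H]2[C@@H]1C/C=C(\C)C(=O)OC(C)(C)C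
F8 | step 9 | (4R,5S,6S)-6-[(2E)-4-tert-butoxy-3-methyl-4-oxobut-2-en-1-yl]-3-{[(tert-butyldimethylsilyl)oxy]methyl}-2-iodo-4,5-(isopropylidenedioxy)cyclohex-2-en-1-one | O=C1C(I)=C(CO[Si](C)(C)C(C)(C)C)[C@H]2OC(C)(C)O[C@H]2[C@@H]1C/C=C(\C)C(=O)OC(C)(C)C
F9 | step 9 | (4R,5S,6S)-6-[(2E)-4-tert-butoxy-3-methyl-4-oxobut-2-en-1-yl]-2-[(1E,6R)-6-(tert-butyldimethylsilyloxy)hept-1-en-1-yl]-3-{[(tert-butyldimethylsilyl)oxy]methyl}-4,5-(isopropylidenedioxy)cyclohex-2-en-1-one | O=C1C(/C=C/CCC[C@@H](C)O[Si](C)(C)C(C)(C)C)=C(CO[Si](C)(C)C(C)(C)C)[C@H]2OC(C)(C)O[C@H]2[C@@H]1C/C=C(\C)C(=O)OC(C)(C)C
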